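**Retrosynthetic overview**
- The target diacid comes from saponification of its monomethyl ester, which comes from hydrogenation of a cinnamic acid.
- Key C–C disconnection (benzylic carbon to α-carbon): Knoevenagel–Doebner aldol-type condensation of an aryl aldehyde with malonic acid, used for both three-carbon arms.
- C–O disconnection of the tetra-ortho-substituted diaryl ether: copper-catalysed Ullmann coupling of a 2,6-dimethoxyphenol carrying a finished propanoate arm with a 4-bromo-3,5-dimethoxybenzaldehyde, whose formyl group activates the bromide and then serves as the aldol acceptor.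
- The phenol partner is made from the 4-hydroxy analogue of that aldehyde by the same condensation, then hydrogenation and esterification.
- No ring is constructed: both benzene rings (ring A, ring B) are bought as substituted benzaldehydes.

Assumption: the target has no stereocentre and no stereogenic double bond, so the structure as drawn is the only stereoisomer and no enantiocontrol is needed.

**Route**

Step 1
Reactants: 1 syringaldehyde (4-hydroxy-3,5-dimethoxybenzaldehyde); 2 malonic acid (propanedioic acid)
Product: 4 (E)-sinapic acid [(E)-3-(4-hydroxy-3,5-dimethoxyphenyl)prop-2-enoic acid], via arylidenemalonic acid 3 (not isolated)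
Conditions: malonic acid (2.5 equiv), piperidine (0.2 equiv), pyridine, 70 °C, 16 h; then aq. HCl
Reagents that add atoms: none
Why: Knoevenagel–Doebner condensation (aldol-type addition of the malonic acid enol to the piperidine-activated aldehyde, dehydration, decarboxylation) gives the E-cinnamic acid, and 70 °C is low enough to avoid a second decarboxylation to the vinylphenol; no stereocentre is formed.

Step 2
Reactants: 4 (E)-sinapic acid
Product: 5 3-(4-hydroxy-3,5-dimethoxyphenyl)propanoic acid
Conditions: H2 (1 atm), 10% Pd/C, MeOH, rt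
Reagents that add atoms: none
Why: Catalytic hydrogenation saturates the conjugated C=C at room temperature while the arene, phenol, methyl ethers and acid are inert; no stereocentre arises.

Step 3
Reactants: 5 3-(4-hydroxy-3,5-dimethoxyphenyl)propanoic acid
Product: 6 methyl 3-(4-hydroxy-3,5-dimethoxyphenyl)propanoate
Conditions: MeOH, H2SO4 (cat.), reflux
Reagents that add atoms: methanol, CO
Why: Fischer esterification masks the acid, which would otherwise bind copper and base in the coupling, and leaves the phenol free because phenols are not alkylated under these acidic conditions.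

Step 4
Reactants: 6 methyl 3-(4-hydroxy-3,5-dimethoxyphenyl)propanoate; 7 4-bromo-3,5-dimethoxybenzaldehyde
Product: 8 methyl 3-[4-(4-formyl-2,6-dimethoxyphenoxy)-3,5-dimethoxyphenyl]propanoate
Conditions: 7 (1.3 equiv), CuI (20 mol%), picolinic acid (40 mol%), anhydrous K3PO4 (2 equiv), DMSO, 110 °C, 24 h, under argon
Reagents that add atoms: none
Why: Ullmann diaryl ether synthesis, in which the picolinate-ligated monovalent copper phenoxide (a ligand system developed for hindered partners) adds oxidatively to the aryl bromide activated by its para-formyl group and reductively eliminates the C–O bond; the electron-rich phenoxide is a good nucleophile, and ester and aldehyde tolerate anhydrous phosphate.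

Step 5
Reactants: 8 methyl 3-[4-(4-formyl-2,6-dimethoxyphenoxy)-3,5-dimethoxyphenyl]propanoate; 2 malonic acid
Product: 10 (E)-3-[4-[2,6-dimethoxy-4-(3-methoxy-3-oxopropyl)phenoxy]-3,5-dimethoxyphenyl]prop-2-enoic acid, via arylidenemalonic acid 9 (not isolated)
Conditions: malonic acid (3 equiv), piperidine (0.2 equiv), pyridine, 90 °C, 6 h; then aq. HCl
Reagents that add atoms: none
Why: Knoevenagel–Doebner condensation, the key aldol-type C–C bond formation, joins malonic acid to the unhindered formyl group and, after dehydration and decarboxylation in hot pyridine, gives the thermodynamically preferred E-cinnamic acid, with the remote methyl ester and the diaryl ether untouched; no stereocentre is created.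

Step 6
Reactants: 10 (E)-3-[4-[2,6-dimethoxy-4-(3-methoxy-3-oxopropyl)phenoxy]-3,5-dimethoxyphenyl]prop-2-enoic acid
Product: 11 3-[4-[2,6-dimethoxy-4-(3-methoxy-3-oxopropyl)phenoxy]-3,5-dimethoxyphenyl]propanoic acid
Conditions: H2 (1 atm), 10% Pd/C, EtOAc/MeOH, rt
Reagents that add atoms: none
Why: Catalytic hydrogenation reduces only the cinnamic C=C, since diaryl ethers and aryl methyl ethers are not hydrogenolysed at 1 atm and room temperature; the alkene geometry is erased and no stereocentre results.

Step 7
Reactants: 11 3-[4-[2,6-dimethoxy-4-(3-methoxy-3-oxopropyl)phenoxy]-3,5-dimethoxyphenyl]propanoic acid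
Product: 12 apteniol E [3,3'-[oxybis(3,5-dimethoxy-4,1-phenylene)]dipropanoic acid]
Conditions: LiOH·H2O (4 equiv), THF/MeOH/H2O, rt; then 1 M HCl to pH 2
Reagents that add atoms: lithium hydroxide, [Li+].[OH-]
Why: Saponification of the unhindered methyl ester followed by acidification gives the symmetric diacid; nothing else in the molecule is base-labile and there is no stereocentre to epimerise.

**Compound list**
1 | syringaldehyde (4-hydroxy-3,5-dimethoxybenzaldehyde) | COc1cc(C=O)cc(OC)c1O | starting material
2 | malonic acid (propanedioic acid) | OC(=O)CC(=O)O | starting material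
3 | 2-[(4-hydroxy-3,5-dimethoxyphenyl)methylidene]propanedioic acid (arylidenemalonic acid, not isolated) | COc1cc(C=C(C(=O)O)C(=O)O)cc(OC)c1O | intermediate
4 | (E)-sinapic acid, (E)-3-(4-hydroxy-3,5-dimethoxyphenyl)prop-2-enoic acid | COc1cc(/C=C/C(=O)O)cc(OC)c1O | intermediate
5 | 3-(4-hydroxy-3,5-dimethoxyphenyl)propanoic acid | COc1cc(CCC(=O)O)cc(OC)c1O | intermediate
6 | methyl 3-(4-hydroxy-3,5-dimethoxyphenyl)propanoate | COC(=O)CCc1cc(OC)c(O)c(OC)c1 | intermediate
7 | 4-bromo-3,5-dimethoxybenzaldehyde | COc1cc(C=O)cc(OC)c1Br | starting material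
8 | methyl 3-[4-(4-formyl-2,6-dimethoxyphenoxy)-3,5-dimethoxyphenyl]propanoate | COC(=O)CCc1cc(OC)c(Oc2c(OC)cc(C=O)cc2OC)c(OC)c1 | intermediate
9 | 2-[[4-[2,6-dimethoxy-4-(3-methoxy-3-oxopropyl)phenoxy]-3,5-dimethoxyphenyl]methylidene]propanedioic acid (arylidenemalonic acid, not isolated) | COC(=O)CCc1cc(OC)c(Oc2c(OC)cc(C=C(C(=O)O)C(=O)O)cc2OC)c(OC)c1 | intermediate
10 | (E)-3-[4-[2,6-dimethoxy-4-(3-methoxy-3-oxopropyl)phenoxy]-3,5-dimethoxyphenyl]prop-2-enoic acid | COC(=O)CCc1cc(OC)c(Oc2c(OC)cc(/C=C/C(=O)O)cc2OC)c(OC)c1 | intermediate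
11 | 3-[4-[2,6-dimethoxy-4-(3-methoxy-3-oxopropyl)phenoxy]-3,5-dimethoxyphenyl]propanoic acid | COC(=O)CCc1cc(OC)c(Oc2c(OC)cc(CCC(=O)O)cc2OC)c(OC)c1 | intermediate
12 | apteniol E, 3,3'-[oxybis(3,5-dimethoxy-4,1-phenylene)]dipropanoic acid (achiral) | COc1cc(CCC(=O)O)cc(OC)c1Oc1c(OC)cc(CCC(=O)O)cc1OC | target

**Step count**
Total steps: 7. Longest linear sequence: 7 steps (1 to 12); 7 is bought and enters at step 4.

**Steps most likely to fail, with fallbacks**

Step 4 (Ullmann coupling). Both partners carry two ortho methoxy groups, so coupling may be slow and 7 may suffer proto-debromination. The fallback is a metal-free arylation with a diaryliodonium salt, a method that tolerates ortho,ortho'-disubstitution on both partners. It sets out from 7. Copper-catalysed halogen exchange (NaI, CuI, N,N'-dimethylethylenediamine, dioxane, 110 °C) gives 4-iodo-3,5-dimethoxybenzaldehyde F1. One-pot oxidation to the trivalent-iodine tosylate (mCPBA, TsOH·H2O, MeCN) and capture with 1,3,5-trimethoxybenzene gives (4-formyl-2,6-dimethoxyphenyl)(2,4,6-trimethoxyphenyl)iodonium tosylate F2. The formyl group has no ortho or para donor and should survive the brief peracid exposure. The potassium phenoxide of 6 (t-BuOK, THF, rt to 40 °C) then adds to iodine, and ligand coupling transfers the more electron-poor formyl-bearing aryl group and expels 2-iodo-1,3,5-trimethoxybenzene. The route is rejoined at 8.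

Step 5 (Knoevenagel–Doebner on 8). Hot pyridine/piperidine could attack the methyl ester, or piperidine could displace the aryloxide para to the activated formyl group. The fallback is a room-temperature reductive Knoevenagel alkylation. It sets out from 8. Meldrum's acid, Hantzsch ester and L-proline (cat.) in EtOH at rt give the condensation product 5-[[4-[2,6-dimethoxy-4-(3-methoxy-3-oxopropyl)phenoxy]-3,5-dimethoxyphenyl]methylidene]-2,2-dimethyl-1,3-dioxane-4,6-dione F3, which is reduced in the flask by hydride transfer to 5-[[4-[2,6-dimethoxy-4-(3-methoxy-3-oxopropyl)phenoxy]-3,5-dimethoxyphenyl]methyl]-2,2-dimethyl-1,3-dioxane-4,6-dione F4. Heating F4 in pyridine/water at 100 °C opens the dioxanedione and decarboxylates it, losing acetone and carbon dioxide. The route is rejoined at 11, so steps 5 and 6 are both replaced.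

Step 1 (Knoevenagel–Doebner on the free phenol). The phenoxide lowers the electrophilicity of the aldehyde, and the 4-hydroxycinnamic acid can decarboxylate further to the vinylphenol. The fallback masks the phenol. It sets out from 1. Benzylation (BnBr, K2CO3, DMF, 60 °C) gives 4-(benzyloxy)-3,5-dimethoxybenzaldehyde F5. Condensation with 2 (pyridine, piperidine, 90 °C) passes through 2-[(4-benzyloxy-3,5-dimethoxyphenyl)methylidene]propanedioic acid F6, formed in the flask, and gives (E)-3-[4-(benzyloxy)-3,5-dimethoxyphenyl]prop-2-enoic acid F7. Hydrogenation (H2, Pd/C, MeOH/EtOAc, rt) saturates the alkene and cleaves the benzyl ether as toluene in one operation. The route is rejoined at 5, so steps 1 and 2 are both replaced.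

**Further compounds**
F1 | step 4 | 4-iodo-3,5-dimethoxybenzaldehyde | COc1cc(C=O)cc(OC)c1I
F2 | step 4 | (4-formyl-2,6-dimethoxyphenyl)(2,4,6-trimethoxyphenyl)iodonium tosylate | COc1cc(C=O)cc(OC)c1[I+]c1c(OC)cc(OC)cc1OC.Cc1ccc(S(=O)(=O)[O-])cc1
F3 | step 5 | 5-[[4-[2,6-dimethoxy-4-(3-methoxy-3-oxopropyl)phenoxy]-3,5-dimethoxyphenyl]methylidene]-2,2-dimethyl-1,3-dioxane-4,6-dione | COC(=O)CCc1cc(OC)c(Oc2c(OC)cc(C=C3C(=O)OC(C)(C)OC3=O)cc2OC)c(OC)c1
F4 | step 5 | 5-[[4-[2,6-dimethoxy-4-(3-methoxy-3-oxopropyl)phenoxy]-3,5-dimethoxyphenyl]methyl]-2,2-dimethyl-1,3-dioxane-4,6-dione | COC(=O)CCc1cc(OC)c(Oc2c(OC)cc(CC3C(=O)OC(C)(C)OC3=O)cc2OC)c(OC)c1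
F5 | step 1 | 4-(benzyloxy)-3,5-dimethoxybenzaldehyde | COc1cc(C=O)cc(OC)c1OCc1ccccc1
F6 | step 1 | 2-[(4-benzyloxy-3,5-dimethoxyphenyl)methylidene]propanedioic acid | COc1cc(C=C(C(=O)O)C(=O)O)cc(OC)c1OCc1ccccc1
F7 | step 1 | (E)-3-[4-(benzyloxy)-3,5-dimethoxyphenyl]prop-2-enoic acid | COc1cc(/C=C/C(=O)O)cc(OC)c1OCc1ccccc1
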